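**Plan** (flavanone numbering: O1, C2–H, C3H2, hemiketal C4; ring A C4a–C8a; ring B C1'–C6')
Retrosynthesis: C3–C4 and O1–C2 are cut together, which opens both six-membered rings of the 2,8-dioxabicyclo[3.3.1]nonane and leaves an achiral aryl salicylate; the ester C4–O bond is cut next (ring A salicylic acid + 2-vinylresorcinol), then the chromene, prenyl and vinyl groups.
Enabling feature: C4 is at the carboxylic acid level, an ester carbon bound to C4a of ring A and to the oxygen on C2' of ring B. O1–C8a=C4a–C4=O is a latent oxa-diene and C2=C3 is a vinyl group ortho to that ester oxygen. Ring B is a symmetric 2-substituted resorcinol, so its second OH needs no protection.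
Forward: ring A is completed first (C-prenylation, propargyl ether, Claisen/6π chromene closure, oxidation to the acid), ring B is made by Wittig methylenation, the halves are joined as the ester, and one isomerisation forms C3–C4, O1–C2 and the hemiketal bridge.
Stereochemistry: C2 (R) is set in the key step by a chiral iridium–bisphosphine catalyst; C4 (R) follows because only one C2/C4 pair can bridge.

Key step: step 7

Assumption: the sense of induction of the bisphosphine in step 7 cannot be predicted for this new reaction, so the antipode that gives the (2R) series is meant.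

Step 1
Reactants: 1 2,4-dihydroxy-6-methoxybenzaldehyde
Product: 2 2,4-dihydroxy-6-methoxy-3-(3-methylbut-2-en-1-yl)benzaldehyde
Conditions: prenyl bromide (1.05 equiv), 10 % aq KOH, 0 °C to rt
Reagents that add atoms: prenyl bromide (1-bromo-3-methylbut-2-ene), CC(C)=CCBr
Why: Phenolate C-prenylation: in water the dianion of 1 reacts with the soft allylic bromide at carbon, and C3, flanked by both phenoxide oxygens and para to the methoxy group, is the most nucleophilic ring position.

Step 2
Reactants: 2 2,4-dihydroxy-6-methoxy-3-(3-methylbut-2-en-1-yl)benzaldehyde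
Product: 3 2-hydroxy-6-methoxy-3-(3-methylbut-2-en-1-yl)-4-[(2-methylbut-3-yn-2-yl)oxy]benzaldehyde
Conditions: 3-chloro-3-methylbut-1-yne, K2CO3, KI (cat.), acetone, reflux
Reagents that add atoms: 3-chloro-3-methylbut-1-yne, CC(C)(Cl)C#C
Why: Williamson-type O-alkylation: the 4-OH is not hydrogen-bonded to the aldehyde and is the more acidic phenol, so it is etherified by the tertiary propargylic chloride while the chelated 2-OH stays free.

Step 3
Reactants: 3 2-hydroxy-6-methoxy-3-(3-methylbut-2-en-1-yl)-4-[(2-methylbut-3-yn-2-yl)oxy]benzaldehyde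
Product: 5 7-hydroxy-5-methoxy-2,2-dimethyl-8-(3-methylbut-2-en-1-yl)-2H-chromene-6-carbaldehyde, via allenyl phenol 4 (not isolated)
Conditions: o-xylene, 145 °C
Reagents that add atoms: none
Why: Aromatic propargyl Claisen rearrangement to C5, the only free ortho position, gives allenyl phenol 4, which closes to the 2,2-dimethyl-2H-chromene by 1,5-hydrogen shift and 6π-oxa-electrocyclisation.

Step 4
Reactants: 5 7-hydroxy-5-methoxy-2,2-dimethyl-8-(3-methylbut-2-en-1-yl)-2H-chromene-6-carbaldehyde
Product: 6 7-hydroxy-5-methoxy-2,2-dimethyl-8-(3-methylbut-2-en-1-yl)-2H-chromene-6-carboxylic acid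
Conditions: NaClO2, NaH2PO4, 2-methylbut-2-ene (large excess), t-BuOH–H2O, 0 °C to rt; acid kept cold and used at once
Reagents that add atoms: sodium chlorite, [Na+].[O-]Cl=O
Why: Pinnick oxidation: chlorous acid converts the aldehyde to the acid, and the excess 2-methylbut-2-ene removes HOCl before it can attack the chromene, the prenyl group or the phenol.

Step 5
Reactants: 7 2,6-dihydroxybenzaldehyde
Product: 8 2-ethenylbenzene-1,3-diol
Conditions: Ph3PCH3Br (3.3 equiv), KOtBu (3.2 equiv), THF, 0 °C to reflux
Reagents that add atoms: methyltriphenylphosphonium bromide, C[P+](c1ccccc1)(c1ccccc1)c1ccccc1.[Br-]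
Why: Wittig methylenation: excess ylide first deprotonates both phenols and then methylenates the aldehyde of the dianion, as is routine for salicylaldehydes.

Step 6
Reactants: 6 7-hydroxy-5-methoxy-2,2-dimethyl-8-(3-methylbut-2-en-1-yl)-2H-chromene-6-carboxylic acid; 8 2-ethenylbenzene-1,3-diol
Product: 10 2-ethenyl-3-hydroxyphenyl 7-hydroxy-5-methoxy-2,2-dimethyl-8-(3-methylbut-2-en-1-yl)-2H-chromene-6-carboxylate, via acid chloride 9 (not isolated)
Conditions: 6, 1-chloro-N,N,2-trimethylprop-1-en-1-amine, CH2Cl2, 0 °C; then 8 (3 equiv), Et3N, DMAP (cat.), −20 °C to rt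
Reagents that add atoms: none
Why: Acyl chloride esterification: the chloroenamine makes 9 under neutral conditions that spare the prenyl, phenol and chromene groups, and the excess of the symmetric diol 8 holds the acylation at the monoester.

Step 7
Reactants: 10 2-ethenyl-3-hydroxyphenyl 7-hydroxy-5-methoxy-2,2-dimethyl-8-(3-methylbut-2-en-1-yl)-2H-chromene-6-carboxylate
Product: 12 (2R,4R)-bridged hemiketal CNP0170313.2 (the 2'-oxygen of 11 bonded to C4 which carries OH; 6'-OH free), via flavanone 11 (not isolated)
Conditions: [Ir(cod)Cl]2 (5 mol %), DTBM-SEGPHOS (11 mol %, the enantiomer that gives 2R), mesitylene, 130 °C, degassed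
Reagents that add atoms: none
Why: Proposed new method: the free ortho-hydroxyl of the salicylate (the future O1) directs oxidative addition of the ester C4–O bond to monovalent iridium, giving a five-membered acyl–iridium phenoxide chelate (trivalent iridium) that still carries the 2-vinylresorcinol as aryloxide; the vinyl group inserts into the Ir–C4 bond with C4 going to the terminal carbon (new C3–C4 bond, η3-benzylic Ir–C2), C–O reductive elimination with the chelated ring A phenoxide closes the pyranone ring, and the released ring B phenol adds to the C4 ketone of 11 to give the hemiketal. The closest known reaction type is the iridium-catalysed, ortho-hydroxyl-directed insertion of a tethered alkene into the acyl C–O bond of aryl salicylates (intramolecular alkene oxyacylation), together with the annulation of the same acyl–metal phenoxide chelate with alkynes to chromones; what is new is a vinyl group directly on the aryloxide ring, which forces the chelating oxygen instead of the ester oxygen to form the C–O bond. Ring closures: the pyranone ring by a formal oxa-[4+2] annulation (C3–C4 by 1,2-migratory insertion, then O1–C2 by reductive elimination from a seven-membered iridacycle), the second ring by 6-exo-trig hemiketalisation. C2 is set by face-selective alkene insertion under the axially chiral bisphosphine and passed on by stereoretentive C–O reductive elimination, and C4 is fixed by C2 because only one C2/C4 pair can close the 2,8-dioxabicyclo[3.3.1]nonane. The step needs acyl delivery to the terminal carbon and the ring A oxygen at the benzylic carbon: closure by the ring B oxygen would require a benzoxete or a 5-endo insertion, and the benzylic position is the one that stabilises iridium as an η3-benzyl, while β-hydride elimination to the chalcone is the pathway that would erode the selectivity.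

**Compound list**
1 | 2,4-dihydroxy-6-methoxybenzaldehyde | COc1cc(O)cc(O)c1C=O | starting material
2 | 2,4-dihydroxy-6-methoxy-3-(3-methylbut-2-en-1-yl)benzaldehyde | COc1cc(O)c(CC=C(C)C)c(O)c1C=O | intermediate
3 | 2-hydroxy-6-methoxy-3-(3-methylbut-2-en-1-yl)-4-[(2-methylbut-3-yn-2-yl)oxy]benzaldehyde | COc1cc(OC(C)(C)C#C)c(CC=C(C)C)c(O)c1C=O | intermediate
4 | 2,4-dihydroxy-6-methoxy-5-(3-methylbuta-1,2-dien-1-yl)-3-(3-methylbut-2-en-1-yl)benzaldehyde (allenyl phenol, not isolated) | COc1c(C=C=C(C)C)c(O)c(CC=C(C)C)c(O)c1C=O | intermediate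
5 | 7-hydroxy-5-methoxy-2,2-dimethyl-8-(3-methylbut-2-en-1-yl)-2H-chromene-6-carbaldehyde | COc1c(C=O)c(O)c(CC=C(C)C)c2OC(C)(C)C=Cc12 | intermediate
6 | 7-hydroxy-5-methoxy-2,2-dimethyl-8-(3-methylbut-2-en-1-yl)-2H-chromene-6-carboxylic acid | COc1c(C(=O)O)c(O)c(CC=C(C)C)c2OC(C)(C)C=Cc12 | intermediate
7 | 2,6-dihydroxybenzaldehyde | O=Cc1c(O)cccc1O | starting material
8 | 2-ethenylbenzene-1,3-diol (2-vinylresorcinol) | C=Cc1c(O)cccc1O | intermediate
9 | 7-hydroxy-5-methoxy-2,2-dimethyl-8-(3-methylbut-2-en-1-yl)-2H-chromene-6-carbonyl chloride (not isolated) | COc1c(C(Cl)=O)c(O)c(CC=C(C)C)c2OC(C)(C)C=Cc12 | intermediate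
10 | 2-ethenyl-3-hydroxyphenyl 7-hydroxy-5-methoxy-2,2-dimethyl-8-(3-methylbut-2-en-1-yl)-2H-chromene-6-carboxylate | COc1c(C(=O)Oc3cccc(O)c3C=C)c(O)c(CC=C(C)C)c2OC(C)(C)C=Cc12 | intermediate
11 | (2R)-2-(2,6-dihydroxyphenyl)-5-methoxy-8,8-dimethyl-10-(3-methylbut-2-en-1-yl)-2,3-dihydro-4H,8H-pyrano[3,2-g]chromen-4-one (open flavanone form, not isolated) | O=C1C[C@H](c2c(O)cccc2O)Oc2c(CC=C(C)C)c3OC(C)(C)C=Cc3c(OC)c12 | intermediate
12 | CNP0170313.2, the (2R,4R) hemiketal of 11 in which one ring B oxygen is bonded to C4, C4 carries OH and the other ring B OH is free | COc1c2c(c(CC=C(C)C)c3c1[C@@]1(O)C[C@@H](O3)c3c(O)cccc3O1)OC(C)(C)C=C2 | target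

**Step count and risks**
Total steps: 7. Longest linear sequence: 6 (steps 1, 2, 3, 4, 6, 7).

Steps most likely to fail:

Step 7 (Proposed new method). The acyl–iridium intermediate may lose CO, may insert the alkene in the 5-endo sense, or may undergo β-hydride elimination to the chalcone, which would then close without stereocontrol. The fallback uses known chemistry, sets out from 6 and 7 and returns at 12. Aldehyde 7 is protected with MOMCl and i-Pr2NEt to give 2,6-bis(methoxymethoxy)benzaldehyde F1. Acid 6 is activated with 1,1'-carbonyldiimidazole and condensed with potassium allyl malonate (MgCl2, Et3N, THF) in a decarboxylative Claisen condensation to the allyl β-keto ester F2. Knoevenagel condensation of F2 with F1 (piperidine, AcOH, toluene, 4 Å sieves) should give the alkylidene β-keto ester F3. A bifunctional cinchona-alkaloid thiourea (10 mol %, toluene, −25 °C; the pseudo-enantiomer that gives 2R) then closes the pyranone ring by enantioselective intramolecular oxa-Michael addition of the ring A phenol, giving the allyl 4-oxoflavan-3-carboxylate F4. Pd(PPh3)4 and morpholine in THF remove the allyl group, and the β-keto acid loses CO2 at room temperature to give the bis-MOM flavanone F5. Dilute HCl in THF–water cleaves both MOM ethers, whereupon the hemiketal should close to 12.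

Step 1. Site selectivity of the C-alkylation may be poor (attack at C5 or at oxygen, double prenylation). The fallback sets out from 1 and returns at 2. Alkylation of the 4-OH of 1 with 3-chloro-3-methylbut-1-yne (K2CO3, KI, acetone) gives the dimethylpropargyl ether F6. Semi-hydrogenation (H2, Pd/CaCO3 poisoned with Pb(OAc)2, quinoline) gives the dimethylallyl ether F7. Aromatic Claisen rearrangement (N,N-diethylaniline, 130 °C) then delivers the allyl unit with transposition to C3, the ortho position favoured by the chelated 2-OH/CHO pair, and gives 2.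

Step 6. Over-acylation to the diester and self-condensation of the hydroxy acid chloride may compete. The fallback sets out from 8 and 9 and returns at 10. Diol 8 is mono-silylated (TBSCl 1 equiv, imidazole, DMF) to the mono-TBS ether F8. F8 is acylated with 9 (Et3N, DMAP, CH2Cl2), now usable in excess, to the silylated ester F9. HF·pyridine in THF removes the silyl group to give 10.

Further compounds
F1 | step 7 | 2,6-bis(methoxymethoxy)benzaldehyde | COCOc1cccc(OCOC)c1C=O
F2 | step 7 | prop-2-en-1-yl 3-[7-hydroxy-5-methoxy-2,2-dimethyl-8-(3-methylbut-2-en-1-yl)-2H-chromen-6-yl]-3-oxopropanoate | COc1c(C(=O)CC(=O)OCC=C)c(O)c(CC=C(C)C)c2OC(C)(C)C=Cc12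
F3 | step 7 | prop-2-en-1-yl 3-[2,6-bis(methoxymethoxy)phenyl]-2-{[7-hydroxy-5-methoxy-2,2-dimethyl-8-(3-methylbut-2-en-1-yl)-2H-chromen-6-yl]carbonyl}prop-2-enoate (E/Z mixture) | COc1c(C(=O)C(=Cc3c(OCOC)cccc3OCOC)C(=O)OCC=C)c(O)c(CC=C(C)C)c2OC(C)(C)C=Cc12
F4 | step 7 | prop-2-en-1-yl (2R)-2-[2,6-bis(methoxymethoxy)phenyl]-5-methoxy-8,8-dimethyl-10-(3-methylbut-2-en-1-yl)-4-oxo-3,4-dihydro-2H,8H-pyrano[3,2-g]chromene-3-carboxylate (C3 epimers and enol) | O=C1C(C(=O)OCC=C)[C@H](c2c(OCOC)cccc2OCOC)Oc2c(CC=C(C)C)c3OC(C)(C)C=Cc3c(OC)c12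
F5 | step 7 | (2R)-2-[2,6-bis(methoxymethoxy)phenyl]-5-methoxy-8,8-dimethyl-10-(3-methylbut-2-en-1-yl)-2,3-dihydro-4H,8H-pyrano[3,2-g]chromen-4-one | O=C1C[C@H](c2c(OCOC)cccc2OCOC)Oc2c(CC=C(C)C)c3OC(C)(C)C=Cc3c(OC)c12
F6 | step 1 | 2-hydroxy-6-methoxy-4-[(2-methylbut-3-yn-2-yl)oxy]benzaldehyde | COc1cc(OC(C)(C)C#C)cc(O)c1C=O
F7 | step 1 | 2-hydroxy-6-methoxy-4-[(2-methylbut-3-en-2-yl)oxy]benzaldehyde | COc1cc(OC(C)(C)C=C)cc(O)c1C=O
F8 | step 6 | 3-[(tert-butyldimethylsilyl)oxy]-2-ethenylphenol | C=Cc1c(O)cccc1O[Si](C)(C)C(C)(C)C
F9 | step 6 | 3-[(tert-butyldimethylsilyl)oxy]-2-ethenylphenyl 7-hydroxy-5-methoxy-2,2-dimethyl-8-(3-methylbut-2-en-1-yl)-2H-chromene-6-carboxylate | COc1c(C(=O)Oc3cccc(O[Si](C)(C)C(C)(C)C)c3C=C)c(O)c(CC=C(C)C)c2OC(C)(C)C=Cc12
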